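## Retrosynthetic overview
1. There is one strategic bond, the alkyl C–O bond (O–CH2) of the ester. Cutting it gives tetracosanoic acid 1 and a phenyl-C2 unit.
2. The phenyl-C2 unit is taken at the alkyne level as phenylacetylene 2. O–H addition to an alkyne is thermodynamically downhill, and a ruthenium vinylidene directs the oxygen to the terminal carbon.
3. The adduct, (Z)-enol ester 3, is only a relay. H2 and the same ruthenium complex saturate it in the same pot to give target 4.
4. No ring is formed, since the benzene ring is bought with 2. No stereocentre is formed and no protecting group is used.

Assumption: the target has no stereocentre and no C=C bond, so the "single enantiomer" is simply the compound itself. Compounds 1 and 2 are taken as catalogue chemicals.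

## Route

Step 1
Reactants: 1 tetracosanoic acid (lignoceric acid, 1.0 equiv); 2 phenylacetylene (1.3 equiv)
Product: 4 2-phenylethyl tetracosanoate, via (Z)-styryl tetracosanoate 3 (not isolated)
Conditions: Ru(cod)(2-methylallyl)2 (2 mol%), Ph2P(CH2)4PPh2 (dppb, 2.2 mol%), PhMe (0.4 M), Ar, 70 °C, 10 h; then H2 (30 bar), 80 °C, 16 h, same pot, no further catalyst; basic Al2O3 plug, crystallise from acetone
Reagents that add atoms: none
Why: Proposed new method: this is an auto-tandem anti-Markovnikov reductive hydroacyloxylation of a terminal alkyne, in which acid 1 protonates off the methallyl ligands to give Ru(O2CR)2(dppb), this divalent ruthenium carboxylate converts 2 into a ruthenium vinylidene whose electrophilic alpha carbon takes up carboxylate so that the new C–O bond forms only at the terminal carbon (protonolysis frees enol ester 3), and the same complex then splits H2 heterolytically across a Ru–O2CR bond to give RuH(O2CR)(dppb), which binds 3 through the C=C bond and the ester carbonyl, inserts, and is hydrogenolysed to 4; both halves are separately known for this catalyst family (ruthenium-vinylidene hydroacyloxylation of 1-alkynes, and carboxylate-assisted homogeneous hydrogenation of enol esters), the closest known net reaction type is the ruthenium-catalysed anti-Markovnikov reductive hydration of terminal alkynes to primary alcohols, and the new element is a carboxylic acid as the O–H partner with one catalyst carrying an alkyne through a C=C relay to a saturated primary ester; no stereocentre is formed, the Z geometry of 3 is erased, and the atom balance is C24H48O2 + C8H6 + H2 = C32H56O2.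

## Compound list
1 | tetracosanoic acid (lignoceric acid) | CCCCCCCCCCCCCCCCCCCCCCCC(=O)O | starting material
2 | phenylacetylene (ethynylbenzene) | C#Cc1ccccc1 | starting material
3 | (Z)-2-phenylethenyl tetracosanoate ((Z)-styryl tetracosanoate) | CCCCCCCCCCCCCCCCCCCCCCCC(=O)O/C=C\c1ccccc1 | intermediate
4 | 2-phenylethyl tetracosanoate | CCCCCCCCCCCCCCCCCCCCCCCC(=O)OCCc1ccccc1 | target

## Step count and risks
Total step count: 1 (one pot, two stages, one work-up).
Longest linear sequence: 1.

Steps most likely to fail: the route has a single step, so the ranking holds one entry.

Step 1 (the proposed new step) has four weak points:
- (a) After the alkyne stage the ruthenium may rest as alkenyl or enynyl species. These could enter the hydride cycle only slowly, leaving 3 unreduced.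
- (b) Insertion that places Ru at the benzylic carbon opens beta-acyloxy elimination. This would return 1 together with styrene, which would then be reduced to ethylbenzene.
- (c) A few percent of Markovnikov addition would end up as the isomeric 1-phenylethyl ester, which must be removed in the crystallisation.
- (d) Any ligand-free ruthenium could collapse to ruthenium metal under H2 and reduce arene rings. The slight excess of dppb is there to prevent this.

The fallback uses known chemistry and makes the acyl C–O bond by nucleophilic acyl substitution instead of O–H addition to a C–C multiple bond. It sets out from 1 and comes back to the route at 4. Acid 1 is heated with SOCl2 (1.5 equiv, cat. DMF, PhMe, 70 °C) to give tetracosanoyl chloride F1. After evaporation, F1 is added to purchased 2-phenylethanol F2 (1.1 equiv) with Et3N (1.3 equiv) and cat. DMAP in CH2Cl2 (0 °C to 35 °C). Aqueous wash and crystallisation from acetone then give 4.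

Further compounds
F1 | step 1 | tetracosanoyl chloride | CCCCCCCCCCCCCCCCCCCCCCCC(=O)Cl
F2 | step 1 | 2-phenylethanol (purchased) | OCCc1ccccc1
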